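**Assumptions.** 2,4,6-Trimethoxyphenol (1), 4-bromo-2,6-dimethoxybenzaldehyde (2) and 5-iodo-1,2,3-trimethoxybenzene (16) are taken as purchasable. The target is achiral, so 26 is used as the racemate; its stereocentre, like those of 28 and 30, disappears on aromatisation. The structures of the key-step precursors and product were checked atom by atom against the target and needed no correction.

Abbreviations used in names: "ABC-aryloxy" = 4-[2,6-dimethoxy-4-(2,4,6-trimethoxyphenoxy)phenoxy]-2,6-dimethoxyphenoxy; "EF-aryloxy" = 3,5-dimethoxy-4-(3,4,5-trimethoxyphenoxy)phenoxy.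

## Structural features

The target is an achiral, linear hexamer of six benzene rings joined by five diaryl ether bonds; it carries fourteen free phenolic hydroxyls and has no stereocentre. Each ether oxygen sits on C4 of one ring, flanked by two C–OH groups, and on the unhindered C1 of the next ring. Rings B to E are therefore 1,2,3,5-tetraoxygenated benzenes, ring A is a 2,4,6-trihydroxyphenyl cap and ring F a 3,4,5-trihydroxyphenoxy (pyrogallol-type) cap. The free polyphenol, and above all the pyrogallol unit of ring F and the para-dioxygenated rings, is oxidised easily by air, most readily in base, so the hydroxyls can be unmasked only in the last step and under argon. The real difficulty is the five C–O bonds at doubly ortho-substituted oxygens, together with the repetitive pattern, which offers no natural handle for telling one ring from another. The key step exploits ring D: its C3 hydroxyl can be a ketene oxygen, C4 and C5 can be the two oxygenated carbons of a cyclobutenone, and C1 can be the oxygen-bearing carbon of an ynol ether. Both ether oxygens of ring D are then attached before the ring exists, one to an sp carbon and one to an sp3 carbon. The cut also falls in the middle and divides the hexamer into a three-ring and a two-ring half.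

## Logic of the disconnections

**32 back to 31.** The thirteen O–alkyl bonds (twelve O–CH3, one O–CH2CH3) are cut last. The reason is the air sensitivity of the free polyphenol: with all oxygens but one capped, every earlier intermediate tolerates copper catalysis, peracid, organolithium and heat, and can be chromatographed. The gain is a single closing operation. The demand is an exhaustive Lewis-acid dealkylation that leaves the five diaryl ether bonds intact, followed by isolation without oxygen.

**31 back to 14 and 26.** In ring D the bonds C1–C6 and C2–C3 are cut, with C3–C4 as the bond that opens and closes again during the cascade. The cut is made here because ring D then forms with both ether oxygens already in place, so no aryl–oxygen coupling at a crowded site is needed for the union of the halves. The gain is a convergent 3 + 2 assembly in which one step closes a ring and forms two skeletal bonds. The demand is regiochemical: the CH carbon of 14 must bond to the carbonyl carbon of the ketene derived from 26. Both partners must also survive about 100 °C.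

**26 back to 23 and 24.** Bonds C1–C2 and C3–C4 of the four-membered ring are cut (a [2+2] retron through ketene 25). The polarity of the two partners places the ethoxy group on C3 and the aryloxy group on C4 without any further control. The gain is a cyclobutenone from an acid chloride and a purchasable alkyne. The demand is that 25 be trapped by 24 faster than it reacts with itself.

**23 back to 22, then to 19 and 20.** The acyl C–Cl bond and then the O–CH2 bond are cut. The ring E oxygen concerned is unhindered, so it can be alkylated at an sp3 carbon by simple substitution. The gain is that the two carbons destined to become C3 and C4 of ring D come from a commodity ester. The demand is only the exclusion of air from the electron-rich phenoxide.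

**19 back to 17, then to 15 and 16.** The C1–O bond of ring E is traced back to a C1–CHO bond (Dakin retron), then the bond between the C4 oxygen of ring E and C1 of ring F is cut. The formyl group is a latent hydroxyl that is already para to the hindered phenol in 15, and it keeps that phenol from being oxidised during coupling. The gain is two steps from commercial materials. The demand is an aryl–oxygen coupling with a doubly ortho-substituted, electron-poor phenoxide.

**14 back to 11, then to 8 and 9.** The triple bond is traced back to a dichloroalkene (two eliminations), and the O–C(sp2) bond to addition of the phenoxide to 10, formed in the flask from 9. This attaches the crowded C4 oxygen of ring C to a rod-like carbon, where the two ortho methoxy groups matter little. The demand is that the organolithium used for the eliminations must not metallate the methoxyarenes.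

**8 back to 6 and 5, then to 3, and finally to 1 and 2 (used twice).** Each cycle cuts a C4–OH bond back to C4–CHO and then the aryl C1–O bond. In 2 the formyl group both activates the para C–Br bond for coupling and is the latent hindered hydroxyl of the next cycle, so the iteration needs no protecting group. The gain is two steps per ring. The demand is a peracid oxidation that consumes only the aldehyde and spares the electron-rich rings.

## Other disconnections considered

**Alternative 1:** The cut removes both aryl–oxygen bonds of ring C: from the C4 oxygen of ring B to C1 of ring C, and from C4 of ring C to the C1 oxygen of ring D.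
- **Forward step.** The cationic complex A1, [(C5H5)Ru(2,5-dichloro-1,3-dimethoxybenzene)]+ with divalent ruthenium, would be treated first with the phenoxide of 5, which should take the unhindered chloride. The phenoxide of the three-ring phenol A2 would then take the chloride flanked by two methoxy groups, giving the ring-C-bound cation A3. Photolytic release of the arene and global demethylation would follow.
- **In favour.** Nucleophilic aromatic substitution on cyclopentadienylruthenium chloroarene cations is an established, mild way to diaryl ethers. The two chlorides are differentiated by sterics in the order in which the nucleophiles are added. All rings are preformed, so no question of ring substitution pattern arises. The product is uniformly methylated.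
- **Against.** Ruthenium is stoichiometric, introduced from [(C5H5)Ru(NCMe)3]PF6. The second substitution must occur at a doubly ortho-substituted carbon of an arene already made more electron-rich by the first aryloxy group, and a methoxy group might be displaced in competition. A2 needs its own hindered coupling between the C4 oxygen of ring D and C1 of ring E, for which the formyl-activation device of the chosen route is not directly usable because ring D must end with a free C1 hydroxyl. A decomplexation step is added after the key step.
- **Comparison.** On structure the two plans are equally convergent, and the alternative is the better one in having no regiochemical decision during ring formation. On mechanism the alternative runs at room temperature by ionic steps, which is milder than heating ketenes, but it must substitute at the flanked aryl carbon, which the chosen plan avoids altogether. On step economy the alternative is probably one or two steps longer and uses a precious metal in stoichiometric amount.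

**Alternative 2:** The cut removes bonds C1–C2 and C4–C5 of ring E.
- **Forward step.** The enolate of keto ester A5 would add in a Michael sense to the aryloxypropiolate A4. A Claisen condensation of the C4 enolate onto the propiolate ester would then close ring E as the resorcinol ester A6. Removal of the ester (hydrolysis and decarboxylation) and demethylation would follow.
- **In favour.** It uses the same principle as the chosen plan: both ether oxygens of the new ring are attached beforehand to an sp and an sp3 carbon, and on this point the two plans are equal. It is better in running at low temperature, in needing neither a strained ring nor a free ketene, and in the one-step access to A5 from 3,4,5-trimethoxyphenol.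
- **Against.** The split is 4 + 1 and not 3 + 2, so A4 needs two more copper/peracid cycles beyond 8 and a carboxylation of the tetramer ynol ether. The conjugate adduct is a β-aryloxyacrylate that could expel the tetramer aryloxide by addition–elimination. Closure through oxygen to a 2-pyranone competes with the desired C-acylation. The ester at C2 of ring E must afterwards be removed from a hindered, electron-rich salicylate.
- **Comparison.** On structure the alternative is less convergent. On mechanism it is an anionic cascade with several competing closures, against a pericyclic cascade with a single polarity-controlled decision. On step economy its longest linear sequence would be roughly three or four steps longer.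

**Alternative 3:** The cut removes the ten aryl C–O(H) bonds at C3 and C5 of rings A to E, each traced back to a C–CHO bond.
- **Forward step.** The decaaldehyde A7 would be assembled by repeated nucleophilic aromatic substitution of phenoxides on aryl fluorides flanked by two formyl groups. 3-Chloroperbenzoic acid and then methanolysis would convert it into the decaphenol A8. Cleavage of the four remaining methyl ethers would finish the synthesis.
- **In favour.** Every diaryl ether bond is made by an unhindered phenoxide at a doubly activated carbon, so the steric problem is turned into an electronic advantage; here the alternative is better than any copper coupling of the chosen route. Only four ethers remain for the final Lewis-acid step, which is also better. The formyl-to-hydroxyl logic is the same as in steps 2, 4 and 8 of the chosen route, so on that point the plans are equal.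
- **Against.** Ten Baeyer–Villiger events must all proceed by aryl migration on rings that carry a second formyl group and only one ortho aryloxy donor. Hydrogen migration to benzoic acids would compete, and any shortfall per site would be compounded over ten sites. A8 is as air-sensitive as the target and still needs a demethylation. The assembly is linear, each incoming unit needs its phenol masked, and the fluoro-dialdehyde monomers are not commodity chemicals.
- **Comparison.** On structure the alternative is linear where the chosen plan is convergent. On mechanism it has the simplest individual reactions but a tenfold late-stage transformation, against one cascade. On step economy it is probably longer.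

Key step: step 12

## Route

Step 1
Reactants: 1 2,4,6-trimethoxyphenol; 2 4-bromo-2,6-dimethoxybenzaldehyde
Product: 3 fragment AB aldehyde: 2,6-dimethoxy-4-(2,4,6-trimethoxyphenoxy)benzaldehyde
Conditions: CuI (10 mol %), picolinic acid (20 mol %), K3PO4, DMSO, 90 °C, Ar
Reagents that add atoms: none
Why: Ullmann diaryl ether coupling; the C–Br carbon of 2 is unhindered and activated by the para formyl group, and picolinate-ligated monovalent copper is the combination suited to doubly ortho-substituted phenoxides.

Step 2
Reactants: 3 fragment AB aldehyde
Product: 5 fragment AB phenol: 2,6-dimethoxy-4-(2,4,6-trimethoxyphenoxy)phenol, via aryl formate 4 (not isolated)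
Conditions: mCPBA, CH2Cl2, 0 °C to rt; Na2S2O3 wash; K2CO3 (cat.), MeOH, rt, Ar
Reagents that add atoms: 3-chloroperbenzoic acid (mCPBA), OOC(=O)c1cccc(Cl)c1
Why: Dakin-type Baeyer–Villiger oxidation; an aryl group with two ortho methoxy donors and a para aryloxy donor should migrate in preference to hydrogen, and catalytic methoxide cleaves the formate under argon.

Step 3
Reactants: 5 fragment AB phenol; 2 4-bromo-2,6-dimethoxybenzaldehyde
Product: 6 fragment ABC aldehyde: 4-[2,6-dimethoxy-4-(2,4,6-trimethoxyphenoxy)phenoxy]-2,6-dimethoxybenzaldehyde
Conditions: CuI (10 mol %), picolinic acid (20 mol %), K3PO4, DMSO, 90 °C, Ar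
Reagents that add atoms: none
Why: The same Ullmann coupling, again between a 2,6-dimethoxyphenoxide and the activated, unhindered bromide, so the iteration needs no protecting group.

Step 4
Reactants: 6 fragment ABC aldehyde
Product: 8 fragment ABC phenol: 4-[2,6-dimethoxy-4-(2,4,6-trimethoxyphenoxy)phenoxy]-2,6-dimethoxyphenol, via aryl formate 7 (not isolated)
Conditions: mCPBA (1.2 equiv), CH2Cl2, 0 °C to rt; Na2S2O3 wash; K2CO3 (cat.), MeOH, rt, Ar
Reagents that add atoms: 3-chloroperbenzoic acid (mCPBA), OOC(=O)c1cccc(Cl)c1
Why: Dakin-type Baeyer–Villiger oxidation as in step 2; a small excess of peracid at 0 °C should oxidise the aldehyde well before it attacks the electron-rich rings.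

Step 5
Reactants: 8 fragment ABC phenol; 9 trichloroethylene
Product: 11 (E)-1,2-dichloroethenyl ether of fragment ABC, via dichloroethyne 10 (not isolated)
Conditions: K2CO3, DMF, 70 °C, Ar, closed vessel
Reagents that add atoms: none
Why: Base-induced loss of HCl from 9 gives 10, to which the phenoxide adds anti to give the E ether; attack on an sp carbon is little affected by the two ortho methoxy groups. Carbonate in DMF replaces potassium hydride, and 10 stays in solution throughout.

Step 6
Reactants: 11 (E)-1,2-dichloroethenyl ether of fragment ABC
Product: 14 ethynyl ether of fragment ABC, via chloroethynyl ether 12 (not isolated), via lithium acetylide 13 (not isolated)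
Conditions: n-BuLi (2.2 equiv), THF, −78 to −40 °C; MeOH, −78 °C
Reagents that add atoms: none
Why: Vinylic deprotonation and loss of LiCl give the chloroalkyne, chlorine–lithium exchange gives the acetylide and methanol protonates it (the standard dichlorovinyl ether route to ynol ethers). At −78 °C these steps should outrun ortho-lithiation of the methoxyarenes.

Step 7
Reactants: 15 syringaldehyde (4-hydroxy-3,5-dimethoxybenzaldehyde); 16 5-iodo-1,2,3-trimethoxybenzene
Product: 17 fragment EF aldehyde: 3,5-dimethoxy-4-(3,4,5-trimethoxyphenoxy)benzaldehyde
Conditions: CuI (10 mol %), picolinic acid (20 mol %), K3PO4, DMSO, 90–100 °C, Ar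
Reagents that add atoms: none
Why: Ullmann coupling of a hindered phenoxide with an aryl iodide whose reacting carbon is unhindered; the iodide offsets the electron-rich ring. The formyl group shields the phenol from oxidation and is the latent C1 hydroxyl of ring E.

Step 8
Reactants: 17 fragment EF aldehyde
Product: 19 fragment EF phenol: 3,5-dimethoxy-4-(3,4,5-trimethoxyphenoxy)phenol, via aryl formate 18 (not isolated)
Conditions: mCPBA, CH2Cl2, 0 °C to rt; Na2S2O3 wash; K2CO3 (cat.), MeOH, rt, Ar
Reagents that add atoms: 3-chloroperbenzoic acid (mCPBA), OOC(=O)c1cccc(Cl)c1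
Why: Dakin-type Baeyer–Villiger oxidation; the para aryloxy donor should favour aryl migration as it does in 3,4,5-trialkoxybenzaldehydes, and the formate is methanolysed in the same operation.

Step 9
Reactants: 19 fragment EF phenol; 20 ethyl bromoacetate
Product: 22 (EF-aryloxy)acetic acid: 2-[3,5-dimethoxy-4-(3,4,5-trimethoxyphenoxy)phenoxy]acetic acid, via ethyl ester 21 (not isolated)
Conditions: K2CO3, DMF, rt, Ar; then aq. NaOH, rt; HCl to pH 2
Reagents that add atoms: sodium hydroxide, [Na+].[OH-]
Why: Williamson etherification of the unhindered ring E phenoxide at a primary α-halo ester, followed by saponification in the same pot.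

Step 10
Reactants: 22 (EF-aryloxy)acetic acid
Product: 23 (EF-aryloxy)acetyl chloride: 2-[3,5-dimethoxy-4-(3,4,5-trimethoxyphenoxy)phenoxy]acetyl chloride
Conditions: (COCl)2, DMF (cat.), CH2Cl2, 0 °C to rt; evaporation, used crude
Reagents that add atoms: oxalyl chloride, ClC(=O)C(Cl)=O
Why: Acid chloride formation through the chloroiminium catalyst; without a Lewis acid the electron-rich ring E should not be acylated.

Step 11
Reactants: 23 (EF-aryloxy)acetyl chloride; 24 ethoxyethyne
Product: 26 racemic 3-ethoxy-4-(EF-aryloxy)cyclobut-2-en-1-one, via aryloxyketene 25 (not isolated)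
Conditions: NEt3, 24 (3 equiv), CH2Cl2, 0 °C to rt, slow addition of 23
Reagents that add atoms: none
Why: Dehydrochlorination gives the aryloxyketene, which adds 24 in a ketene–alkyne [2+2] cycloaddition; the ketene carbonyl carbon bonds to the CH carbon of 24, so ethoxy ends on C3 and aryloxy on C4. The C4 stereocentre forms as the racemate without control and is destroyed in step 12.

Step 12
Reactants: 14 ethynyl ether of fragment ABC; 26 racemic 3-ethoxy-4-(EF-aryloxy)cyclobut-2-en-1-one
Product: 31 hexamer monophenol (ring D: OH at C3 and OEt at C5; twelve methyl ethers elsewhere), via vinylketene 27 (not isolated), via vinylcyclobutenone 28 (not isolated), via dienylketene 29 (not isolated), via cyclohexadienone 30 (not isolated)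
Conditions: PhMe, 105 °C, Ar, sealed tube; 26 (1.3 equiv)
Reagents that add atoms: none
Why: Danheiser benzannulation, a thermal pericyclic cascade: 26 should open by conrotatory 4-electron electrocyclic ring opening, its C4 aryloxy donor turning outward, to vinylketene 27. The ketene C=C bond of 27 and the triple bond of 14 then combine in a [2+2] cycloaddition in which the CH carbon of 14 bonds to the ketene carbonyl carbon (C2–C3 of ring D) and the oxygen-bearing carbon to the ketene α-carbon (C1–C6), giving 28. A second 4-electron opening of 28 gives dienylketene 29, and ring D closes by thermal disrotatory 6-electron electrocyclisation between the ketene carbon and the aryloxy-bearing diene terminus (C3–C4 re-formed) to 30, which enolises irreversibly to the phenol 31. The closest known reaction type is the benzannulation of cyclobutenones with alkoxy- and silyloxyalkynes to resorcinol monoethers; only the substitution is new, an aryl ynol ether and a 3-alkoxy-4-aryloxycyclobutenone. No stereocentre remains: those of 26, 28 and 30 are racemic and are erased on aromatisation. The one selectivity needed is regiochemical, the ring C oxygen meta to the new hydroxyl, and it follows from the polarity match between the oxygen-activated CH terminus of 14 and the electrophilic central carbon of the ketene. The aryl ynol ether has no β-hydrogen for retro-ene loss of ketene and both ortho positions of ring C are blocked, so it should tolerate the temperature, and the small excess of 26 covers loss of ketene by self-reaction.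

Step 13
Reactants: 31 hexamer monophenol
Product: 32 target hexamer with fourteen free hydroxyls (CNP0187343.0)
Conditions: BBr3 (about 30 equiv), CH2Cl2, −78 °C to rt, Ar; MeOH then degassed H2O, 0 °C; Sephadex LH-20, degassed MeOH, Ar
Reagents that add atoms: none
Why: Lewis-acid ether cleavage; boron coordinates each alkoxy oxygen and bromide attacks the methyl or ethyl carbon, while the diaryl ether oxygens offer no sp3 carbon and should survive. Hydrolysis of the aryl borates frees the phenols, which are kept under argon.

## Compound list

1 | 2,4,6-trimethoxyphenol | COc1cc(OC)c(O)c(OC)c1 | starting material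
2 | 4-bromo-2,6-dimethoxybenzaldehyde | COc1cc(Br)cc(OC)c1C=O | starting material
3 | 2,6-dimethoxy-4-(2,4,6-trimethoxyphenoxy)benzaldehyde (fragment AB aldehyde) | COc1cc(OC)c(Oc2cc(OC)c(C=O)c(OC)c2)c(OC)c1 | intermediate
4 | 2,6-dimethoxy-4-(2,4,6-trimethoxyphenoxy)phenyl formate | COc1cc(OC)c(Oc2cc(OC)c(OC=O)c(OC)c2)c(OC)c1 | intermediate
5 | 2,6-dimethoxy-4-(2,4,6-trimethoxyphenoxy)phenol (fragment AB phenol) | COc1cc(OC)c(Oc2cc(OC)c(O)c(OC)c2)c(OC)c1 | intermediate
6 | 4-[2,6-dimethoxy-4-(2,4,6-trimethoxyphenoxy)phenoxy]-2,6-dimethoxybenzaldehyde (fragment ABC aldehyde) | COc1cc(OC)c(Oc2cc(OC)c(Oc3cc(OC)c(C=O)c(OC)c3)c(OC)c2)c(OC)c1 | intermediate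
7 | 4-[2,6-dimethoxy-4-(2,4,6-trimethoxyphenoxy)phenoxy]-2,6-dimethoxyphenyl formate | COc1cc(OC)c(Oc2cc(OC)c(Oc3cc(OC)c(OC=O)c(OC)c3)c(OC)c2)c(OC)c1 | intermediate
8 | 4-[2,6-dimethoxy-4-(2,4,6-trimethoxyphenoxy)phenoxy]-2,6-dimethoxyphenol (fragment ABC phenol) | COc1cc(OC)c(Oc2cc(OC)c(Oc3cc(OC)c(O)c(OC)c3)c(OC)c2)c(OC)c1 | intermediate
9 | trichloroethylene | ClC=C(Cl)Cl | starting material
10 | dichloroethyne | ClC#CCl | intermediate
11 | (E)-1,2-dichloroethenyl ether of 8 (on the C4 oxygen of ring C) | Cl/C=C(/Cl)Oc1c(OC)cc(Oc2c(OC)cc(Oc3c(OC)cc(OC)cc3OC)cc2OC)cc1OC | intermediate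
12 | chloroethynyl ether of 8 | ClC#COc1c(OC)cc(Oc2c(OC)cc(Oc3c(OC)cc(OC)cc3OC)cc2OC)cc1OC | intermediate
13 | lithium acetylide of the ethynyl ether of 8 | [Li]C#COc1c(OC)cc(Oc2c(OC)cc(Oc3c(OC)cc(OC)cc3OC)cc2OC)cc1OC | intermediate
14 | ethynyl ether of 8: 2-(ethynyloxy)-5-[2,6-dimethoxy-4-(2,4,6-trimethoxyphenoxy)phenoxy]-1,3-dimethoxybenzene | C#COc1c(OC)cc(Oc2c(OC)cc(Oc3c(OC)cc(OC)cc3OC)cc2OC)cc1OC | intermediate
15 | syringaldehyde (4-hydroxy-3,5-dimethoxybenzaldehyde) | COc1cc(C=O)cc(OC)c1O | starting material
16 | 5-iodo-1,2,3-trimethoxybenzene | COc1cc(I)cc(OC)c1OC | starting material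
17 | 3,5-dimethoxy-4-(3,4,5-trimethoxyphenoxy)benzaldehyde (fragment EF aldehyde) | COc1cc(C=O)cc(OC)c1Oc2cc(OC)c(OC)c(OC)c2 | intermediate
18 | 3,5-dimethoxy-4-(3,4,5-trimethoxyphenoxy)phenyl formate | COc1cc(OC=O)cc(OC)c1Oc2cc(OC)c(OC)c(OC)c2 | intermediate
19 | 3,5-dimethoxy-4-(3,4,5-trimethoxyphenoxy)phenol (fragment EF phenol) | COc1cc(O)cc(OC)c1Oc2cc(OC)c(OC)c(OC)c2 | intermediate
20 | ethyl bromoacetate | CCOC(=O)CBr | starting material
21 | ethyl 2-[3,5-dimethoxy-4-(3,4,5-trimethoxyphenoxy)phenoxy]acetate | CCOC(=O)COc1cc(OC)c(Oc2cc(OC)c(OC)c(OC)c2)c(OC)c1 | intermediate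
22 | 2-[3,5-dimethoxy-4-(3,4,5-trimethoxyphenoxy)phenoxy]acetic acid | OC(=O)COc1cc(OC)c(Oc2cc(OC)c(OC)c(OC)c2)c(OC)c1 | intermediate
23 | 2-[3,5-dimethoxy-4-(3,4,5-trimethoxyphenoxy)phenoxy]acetyl chloride | ClC(=O)COc1cc(OC)c(Oc2cc(OC)c(OC)c(OC)c2)c(OC)c1 | intermediate
24 | ethoxyethyne | CCOC#C | starting material
25 | 2-(EF-aryloxy)ethen-1-one (aryloxyketene) | O=C=COc1cc(OC)c(Oc2cc(OC)c(OC)c(OC)c2)c(OC)c1 | intermediate
26 | racemic 3-ethoxy-4-[3,5-dimethoxy-4-(3,4,5-trimethoxyphenoxy)phenoxy]cyclobut-2-en-1-one | CCOC1=CC(=O)C1Oc2cc(OC)c(Oc3cc(OC)c(OC)c(OC)c3)c(OC)c2 | intermediate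
27 | (Z)-3-ethoxy-4-(EF-aryloxy)buta-1,3-dien-1-one (vinylketene; aryloxy trans to the ketene carbon) | O=C=C/C(OCC)=C/Oc1cc(OC)c(Oc2cc(OC)c(OC)c(OC)c2)c(OC)c1 | intermediate
28 | racemic 3-(ABC-aryloxy)-4-[(Z)-1-ethoxy-2-(EF-aryloxy)ethenyl]cyclobut-2-en-1-one | O=C1C=C(Oc2c(OC)cc(Oc3c(OC)cc(Oc4c(OC)cc(OC)cc4OC)cc3OC)cc2OC)C1/C(OCC)=C/Oc5cc(OC)c(Oc6cc(OC)c(OC)c(OC)c6)c(OC)c5 | intermediate
29 | (3E,5Z)-3-(ABC-aryloxy)-5-ethoxy-6-(EF-aryloxy)hexa-1,3,5-trien-1-one (dienylketene) | O=C=C/C(Oc1c(OC)cc(Oc2c(OC)cc(Oc3c(OC)cc(OC)cc3OC)cc2OC)cc1OC)=C\C(OCC)=C\Oc4cc(OC)c(Oc5cc(OC)c(OC)c(OC)c5)c(OC)c4 | intermediate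
30 | racemic 3-(ABC-aryloxy)-5-ethoxy-6-(EF-aryloxy)cyclohexa-2,4-dien-1-one | O=C1C=C(Oc2c(OC)cc(Oc3c(OC)cc(Oc4c(OC)cc(OC)cc4OC)cc3OC)cc2OC)C=C(OCC)C1Oc5cc(OC)c(Oc6cc(OC)c(OC)c(OC)c6)c(OC)c5 | intermediate
31 | hexamer monophenol: 5-(ABC-aryloxy)-3-ethoxy-2-(EF-aryloxy)phenol (ring D: C1 O–ring C, C3 OH, C4 O–ring E, C5 OEt) | COc1cc(OC)c(Oc2cc(OC)c(Oc3cc(OC)c(Oc4cc(O)c(Oc5cc(OC)c(Oc6cc(OC)c(OC)c(OC)c6)c(OC)c5)c(OCC)c4)c(OC)c3)c(OC)c2)c(OC)c1 | intermediate
32 | target: linear para-linked hexamer, rings A to F, each ether oxygen flanked by two hydroxyls; ring A 2,4,6-trihydroxyphenyl, ring F 3,4,5-trihydroxyphenoxy; fourteen OH | Oc1cc(O)c(Oc2cc(O)c(Oc3cc(O)c(Oc4cc(O)c(Oc5cc(O)c(Oc6cc(O)c(O)c(O)c6)c(O)c5)c(O)c4)c(O)c3)c(O)c2)c(O)c1 | target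

## Step count and least certain steps

Total: 13 steps. Longest linear sequence: 8 steps (steps 1 to 6, 12 and 13); the fragment EF branch contributes steps 7 to 11.

**Step 12 (key step).** The cycloaddition may be too slow, because an aryloxyalkyne is a weaker ketenophile than an alkoxyalkyne and the vinylketene carries two donor groups. The ketene would then be lost to self-reaction or to acylation of the product phenol; the latter can be reversed by brief methanolysis with K2CO3. The fallback gives up the benzannulation and continues the copper/peracid iteration in a linear way from 8. Ullmann coupling of 8 with 2 would give the fragment ABCD aldehyde F1, and peracid oxidation through the formate F2 the fragment ABCD phenol F3. A second cycle with 2 would give the fragment ABCDE aldehyde F4 and, through the formate F5, the fragment ABCDE phenol F6. Coupling of F6 with 16 would give the tetradecamethyl ether F7, and BBr3 would convert F7 into 32, where the route is rejoined.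

**Step 11.** The aryloxyketene may oligomerise under the amine base faster than it is captured by the volatile alkyne, and the product, a vinylogous ester, may hydrolyse on silica. The fallback generates the same vinylketene without any cyclobutenone. Phenol 19 would be alkylated with commercial ethyl (E)-4-chloro-3-ethoxybut-2-enoate (K2CO3, DMF) to ethyl (E)-3-ethoxy-4-(EF-aryloxy)but-2-enoate F8. Saponification would give the acid F9 and oxalyl chloride the acid chloride F10. Slow addition of F10 to NEt3 and 14 in hot toluene should cause 1,4-dehydrochlorination to vinylketene 27, which enters the cascade of step 12 and rejoins the route at 31.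

**Step 5.** Addition of the crowded, oxidation-prone phenoxide to dichloroethyne may stay incomplete at the temperature that carbonate requires, and the volatile, hazardous intermediate limits how hard the reaction can be pushed. The fallback uses the carbon that the ring C oxygen already carries after the peracid stage of step 4. Formate 7 would be isolated and converted with CBr4 and PPh3 (dibromoolefination of the formyl group) into the 2,2-dibromoethenyl ether of fragment ABC F11. Treatment with n-BuLi at −78 °C (Corey–Fuchs-type elimination and exchange) would lead to acetylide 13 and, after methanol, to 14, where the route is rejoined. This path avoids trichloroethylene altogether.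

**Step 7.** The coupling may stall, since the phenoxide is both electron-poor and doubly ortho-substituted and the iodide is electron-rich; reduction of the iodide would then dominate. The fallback changes the bond-forming manifold to an oxidative Chan–Lam coupling. Syringaldehyde 15 and 3,4,5-trimethoxyphenylboronic acid, with Cu(OAc)2 (divalent copper), pyridine and molecular sieves in CH2Cl2 under air at room temperature, should give 17 directly, rejoining the route at 17. The aryl partner is then the nucleophilic component, and acidic phenols are well tolerated. No new compound arises (F0).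

**Step 13.** Cleavage at thirteen sites may remain incomplete, and the free polyphenol may be degraded by oxidation during chromatography. The fallback isolates through a stable derivative. After the BBr3 treatment of 31 the crude product would be acetylated at once (Ac2O, pyridine) to the tetradecaacetate F12, which can be purified on silica in air and, if under-cleaved material is present, separated from it. Deacetylation of F12 with catalytic NaOMe in degassed methanol under argon, followed by neutralisation with acidic resin, would return 32.

## Further compounds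

F1 | step 12 | fragment ABCD aldehyde: 2,6-dimethoxybenzaldehyde carrying the ABC-aryloxy group at C4 | COc1cc(OC)c(Oc2cc(OC)c(Oc3cc(OC)c(Oc4cc(OC)c(C=O)c(OC)c4)c(OC)c3)c(OC)c2)c(OC)c1
F2 | step 12 | fragment ABCD formate: 4-(ABC-aryloxy)-2,6-dimethoxyphenyl formate | COc1cc(OC)c(Oc2cc(OC)c(Oc3cc(OC)c(Oc4cc(OC)c(OC=O)c(OC)c4)c(OC)c3)c(OC)c2)c(OC)c1
F3 | step 12 | fragment ABCD phenol: 4-(ABC-aryloxy)-2,6-dimethoxyphenol | COc1cc(OC)c(Oc2cc(OC)c(Oc3cc(OC)c(Oc4cc(OC)c(O)c(OC)c4)c(OC)c3)c(OC)c2)c(OC)c1
F4 | step 12 | fragment ABCDE aldehyde (pentamer, formyl at C4 of ring E, eleven methyl ethers) | COc1cc(OC)c(Oc2cc(OC)c(Oc3cc(OC)c(Oc4cc(OC)c(Oc5cc(OC)c(C=O)c(OC)c5)c(OC)c4)c(OC)c3)c(OC)c2)c(OC)c1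
F5 | step 12 | fragment ABCDE formate (pentamer, formyloxy at C4 of ring E) | COc1cc(OC)c(Oc2cc(OC)c(Oc3cc(OC)c(Oc4cc(OC)c(Oc5cc(OC)c(OC=O)c(OC)c5)c(OC)c4)c(OC)c3)c(OC)c2)c(OC)c1
F6 | step 12 | fragment ABCDE phenol (pentamer, free hydroxyl at C4 of ring E) | COc1cc(OC)c(Oc2cc(OC)c(Oc3cc(OC)c(Oc4cc(OC)c(Oc5cc(OC)c(O)c(OC)c5)c(OC)c4)c(OC)c3)c(OC)c2)c(OC)c1
F7 | step 12 | tetradecamethyl ether of the hexamer | COc1cc(OC)c(Oc2cc(OC)c(Oc3cc(OC)c(Oc4cc(OC)c(Oc5cc(OC)c(Oc6cc(OC)c(OC)c(OC)c6)c(OC)c5)c(OC)c4)c(OC)c3)c(OC)c2)c(OC)c1
F8 | step 11 | ethyl (E)-3-ethoxy-4-(EF-aryloxy)but-2-enoate | CCOC(=O)/C=C(/OCC)COc1cc(OC)c(Oc2cc(OC)c(OC)c(OC)c2)c(OC)c1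
F9 | step 11 | (E)-3-ethoxy-4-(EF-aryloxy)but-2-enoic acid | OC(=O)/C=C(/OCC)COc1cc(OC)c(Oc2cc(OC)c(OC)c(OC)c2)c(OC)c1
F10 | step 11 | (E)-3-ethoxy-4-(EF-aryloxy)but-2-enoyl chloride | ClC(=O)/C=C(/OCC)COc1cc(OC)c(Oc2cc(OC)c(OC)c(OC)c2)c(OC)c1
F11 | step 5 | 2,2-dibromoethenyl ether of fragment ABC (on the C4 oxygen of ring C) | BrC(Br)=COc1c(OC)cc(Oc2c(OC)cc(Oc3c(OC)cc(OC)cc3OC)cc2OC)cc1OC
F0 | step 7 | none | none
F12 | step 13 | tetradecaacetate of 32 | CC(=O)Oc1cc(OC(C)=O)c(Oc2cc(OC(C)=O)c(Oc3cc(OC(C)=O)c(Oc4cc(OC(C)=O)c(Oc5cc(OC(C)=O)c(Oc6cc(OC(C)=O)c(OC(C)=O)c(OC(C)=O)c6)c(OC(C)=O)c5)c(OC(C)=O)c4)c(OC(C)=O)c3)c(OC(C)=O)c2)c(OC(C)=O)c1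
A1 | alternative 1 | (cyclopentadienyl)(2,5-dichloro-1,3-dimethoxybenzene)ruthenium cation, divalent ruthenium, eta-6 arene | COc1cc(Cl)cc(OC)c1Cl.[Ru+2].c1cc[cH-]c1
A2 | alternative 1 | fragment DEF phenol: 3,5-dimethoxy-4-(EF-aryloxy)phenol | COc1cc(O)cc(OC)c1Oc2cc(OC)c(Oc3cc(OC)c(OC)c(OC)c3)c(OC)c2
A3 | alternative 1 | cation of the tetradecamethyl hexamer with (C5H5)Ru eta-6 bound to ring C, divalent ruthenium | COc1cc(OC)c(Oc2cc(OC)c(Oc3cc(OC)c(Oc4cc(OC)c(Oc5cc(OC)c(Oc6cc(OC)c(OC)c(OC)c6)c(OC)c5)c(OC)c4)c(OC)c3)c(OC)c2)c(OC)c1.[Ru+2].c1cc[cH-]c1
A4 | alternative 2 | methyl 3-(fragment ABCD oxy)prop-2-ynoate (ynol ether on the C4 oxygen of ring D) | COC(=O)C#COc1c(OC)cc(Oc2c(OC)cc(Oc3c(OC)cc(Oc4c(OC)cc(OC)cc4OC)cc3OC)cc2OC)cc1OC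
A5 | alternative 2 | methyl 3-oxo-4-(3,4,5-trimethoxyphenoxy)butanoate | COC(=O)CC(=O)COc1cc(OC)c(OC)c(OC)c1
A6 | alternative 2 | hexamer dodecamethyl ether with free hydroxyls at C3 and C5 and a methyl ester at C2 of ring E | COc1cc(OC)c(Oc2cc(OC)c(Oc3cc(OC)c(Oc4cc(OC)c(Oc5cc(O)c(Oc6cc(OC)c(OC)c(OC)c6)c(O)c5C(=O)OC)c(OC)c4)c(OC)c3)c(OC)c2)c(OC)c1
A7 | alternative 3 | hexamer decaaldehyde: formyl at C3 and C5 of rings A to E, methoxy at C1 of ring A, ring F trimethoxy | COc1cc(C=O)c(Oc2cc(C=O)c(Oc3cc(C=O)c(Oc4cc(C=O)c(Oc5cc(C=O)c(Oc6cc(OC)c(OC)c(OC)c6)c(C=O)c5)c(C=O)c4)c(C=O)c3)c(C=O)c2)c(C=O)c1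
A8 | alternative 3 | hexamer with ten free hydroxyls on rings A to E and four methyl ethers (C1 of ring A, ring F) | COc1cc(O)c(Oc2cc(O)c(Oc3cc(O)c(Oc4cc(O)c(Oc5cc(O)c(Oc6cc(OC)c(OC)c(OC)c6)c(O)c5)c(O)c4)c(O)c3)c(O)c2)c(O)c1
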